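the same everywhere: X 2.6 mM (held)
- elm: L 0.10 M; run made earlier
- flask: L 0.050 M; time 30 min

- elm (time / min: J / %, L / %): 0.500: 3.0, 62.2; 1.00: 9.1, 40.0; 2.50: 14.8, 7.1; 6.00: 17.4, 0

(readings scatter by 1 percentage point)

- at the start none of X is in solution
- Z is what X becomes in solution

- amount of J at 30 min, in percent of the L charged
- concentration of Z in solution at 15 min, in percent of saturation
- the change that raises the amount of J at 30 min, in percent of the L charged most ("none" if none brings more than 2 percentage points) (south / south-east / none)
- amount of J at 30 min, in percent of the L charged, after south-east

- south: doubling the saturation concentration of X, all else as stated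
- south-east: doubling the transfer coefficient of X, all else as stated

If [Z] held one value throughout, a fixed share of L would become J, so I first ask how far the elm run falls short of its late share. In the elm run, the share of L turned to J (its selectivity) reads 17.3% between 1.00 min and 2.50 min, and a higher 36.6% after 2.50 min. L falls throughout, so I leave the rate of J aside, and I read the rise in the share as [Z] recovering. The tail need not be at saturation, so I use its share, with the scatter of its readings, as a reference and not as the saturated share.

The elm total of 17.4% then means a mean fullness f, [Z] as a fraction of its tail value, of 47.5%. I let f fall in step with the J made, and call A the gas allowance: the J at which f would reach nothing. The elm run gives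

J = share × [L]₀ × f, f = 1 − J/A, A = 33.2 mM.

**Charge of L.** For this flask I start from the elm f and go round:

J = 8.70 mM, so f = 73.8%, so J = 13.5 mM.

The rounds swing, then close at 11.8 mM, which is 23.6% of the charge.

**Transfer coefficient.** South-east doubles A, which gives 28.7%.

**Saturation.** South also doubles A, and it lifts the share to 53.6%, which gives 38.2%. So I choose south.

In the elm run L reads 0% at 6.00 min, so I expect [Z] near saturation at 15 min.

The forecast says 22%, 100%, south and 26.5%, on the ground that “so most L goes by a Z-independent waste path”. It stands below my 23.6% and 28.7%, but it chooses the same change.

The flask gives 25.5% and 99.3%. South adds 13 percentage points, south-east adds 8 points, and south-east reaches 33.5%.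

    X ⇌ Z, rate k1*(csat - [Z]) (kL = 3.40 min⁻¹)
    L + Z → J (k = 390 M⁻¹ min⁻¹)
    L → E (k = 0.720 min⁻¹)
    Z → D (k = 0.0200 min⁻¹)
    L + J → Q (k = 1.40 M⁻¹ min⁻¹)
    L ⇌ G (K = 23.0, k = 0.0990 min⁻¹)

The flask's J of 12.8 mM is 38.6% of A, the drawdown of [Z] that the rule assigns to it. The neighbouring flask holds 0.020 M of L, so the same reckoning starts from 7.32 mM and closes at 6.00 mM, or 30.0% of its charge. That neighbouring flask gives 34.6%.

(The data are calculated from invented constants, noise included.)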